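**Retrosynthetic overview**
1. Target 18 ⇒ peripheral double epoxidation, O‑8 tigloylation and C‑13 methylenation ⇒ 8β‑hydroxy‑13‑nor‑6α,12‑olide 12.
2. 12 ⇒ C‑6 by OH‑directed reduction and lactonisation, C‑8/C‑7 by asymmetric transfer hydrogenation with dynamic kinetic resolution ⇒ ten‑membered β‑diketone ester 9, which has no fixed stereocentre.
3. 9 ⇒ C‑7 alkylation and Grob ring expansion (C‑4–C‑10 cleaved, both E‑alkenes formed) ⇒ hydroazulenedione phosphate 6.
4. 6 ⇒ reductive cleavage of C‑5–C‑9 (ring C: five → seven) ⇒ 5‑4‑5 photoadduct 5 ⇒ cyclopent‑4‑ene‑1,3‑dione plus the allylic phosphate of 2,3‑dimethylcyclopentenone.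
5. Ring order: two five‑membered rings → 5‑4‑5 tricycle → 5‑7 bicycle → ten‑membered ring → γ‑lactone → two oxiranes.

Assumption: germacrane numbering (C‑1 to C‑15) is used for every intermediate. Compounds 2–6 are racemic and 8–9 carry no fixed stereocentre, so absolute configuration enters in step 6.

**Step 1**
Reactants: 1 2,3‑dimethylcyclopent‑2‑en‑1‑one
Product: 2 (±)‑2,3‑dimethylcyclopent‑2‑en‑1‑ol
Conditions: NaBH4, CeCl3·7H2O, MeOH, 0 °C
Reagents that add atoms: none
Why: Luche reduction gives clean 1,2‑reduction of the tetrasubstituted enone, and the racemic carbinol centre (C‑1) is harmless because step 5 erases it.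

**Step 2**
Reactants: 2 (±)‑2,3‑dimethylcyclopent‑2‑en‑1‑ol
Product: 3 (±)‑diethyl 2,3‑dimethylcyclopent‑2‑en‑1‑yl phosphate
Conditions: ClP(O)(OEt)2, pyridine, CH2Cl2, 0 °C, used without chromatography
Reagents that add atoms: diethyl chlorophosphate, CCOP(=O)(Cl)OCC
Why: O‑phosphorylation installs a bulky nucleofuge that has no acidic α‑hydrogens (unlike a mesylate) and tolerates light, Zn/AcOH and amide bases.

**Step 3**
Reactants: 3 (±)‑diethyl 2,3‑dimethylcyclopent‑2‑en‑1‑yl phosphate; 4 cyclopent‑4‑ene‑1,3‑dione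
Product: 5 (±)‑diethyl (1,7‑dimethyl‑3,5‑dioxotricyclo[5.3.0.0^2,6]decan‑10‑yl) phosphate (cis‑anti‑cis; phosphate cis to both angular methyls)
Conditions: hν (366 nm), CH2Cl2, −20 °C, 3 (2 equiv)
Reagents that add atoms: none
Why: Enone–alkene [2+2] photocycloaddition through the triplet 1,4‑biradical forms C‑4–C‑5 and C‑9–C‑10 and both quaternary centres; the symmetric enedione removes any regiochemical question, and attack anti to the phosphate places O‑1 cis to the methyls.

**Step 4**
Reactants: 5 the tricyclic dione phosphate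
Product: 6 (±)‑diethyl (cis‑3a,8a‑dimethyl‑5,7‑dioxodecahydroazulen‑1‑yl) phosphate (phosphate cis to the methyls)
Conditions: Zn dust, AcOH/THF, 23 °C, ultrasound
Reagents that add atoms: none
Why: Two‑electron reductive cleavage of the strained 1,4‑dicarbonyl bond C‑5–C‑9 (flanked by C‑6=O and C‑8=O) expands ring C from five to seven members; C‑5 and C‑9 become CH2, so any syn/anti photoadduct mixture converges.

**Step 5**
Reactants: 6 the hydroazulenedione phosphate; 7 methyl bromoacetate
Product: 9 methyl 2‑[(3E,7E)‑4,8‑dimethyl‑2,10‑dioxocyclodeca‑3,7‑dien‑1‑yl]acetate, via lithium diketonate 8 (not isolated)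
Conditions: LiN(iPr)2 (2.3 equiv), THF, −78 → 0 °C; then 7, DMPU, 0 → 23 °C
Reagents that add atoms: none
Why: Proposed new method: a β‑diketone‑dianion‑driven Grob (1,4‑) fragmentation across two vicinal quaternary carbons, in which the first equivalent of base gives the C‑7 diketonate and the second removes kinetically a proton from the less hindered γ‑carbon C‑5 (C‑9 is screened by the neighbouring phosphate); the C‑5 lone pair, the C‑4–C‑10 σ‑bond and the pseudo‑equatorial C‑1–O bond are anti‑periplanar, so electron flow C‑5→C‑4 and C‑4–C‑10→C‑10=C‑1 expels diethyl phosphate and opens the bicyclo[5.3.0]decane to the ten‑membered ring; the phosphate cis to the methyls gives the (E)‑1(10)‑alkene and the conformer with C‑3 anti to C‑6 gives the (E)‑4‑enone, the driving force being relief of the eclipsed methyls and collapse of a localised carbanion to diketonate 8, which is C‑alkylated at C‑7 in the same flask; the closest known reaction types are the enolate‑assisted 1,4‑fragmentation of mesyloxy‑decalin carbaldehydes and the Wharton–Grob fragmentation of 1,3‑diol monosulfonates.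

**Step 6**
Reactants: 9 the β‑diketone ester
Product: 10 methyl 8β‑hydroxy‑6‑oxo‑13‑norgermacra‑1(10)E,4E‑dien‑12‑oate (H‑7α)
Conditions: the appropriate enantiomer of RuCl(TsDPEN)(p‑cymene) (2 mol %), HCO2Na, H2O/CH2Cl2, 30 °C
Reagents that add atoms: none
Why: Noyori–Ikariya asymmetric transfer hydrogenation with dynamic kinetic resolution reduces only the non‑conjugated, more electrophilic C‑8 carbonyl while C‑7 racemises through the enol; with the branched C‑7 side taking the place of the aryl group in the quadrant model, the chosen hand of the catalyst sets 8R (8β‑OH) and the syn C‑7 centre, and the strained cis‑8,12‑lactone does not close.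

**Step 7**
Reactants: 10 the β‑hydroxy ketone ester
Product: 12 8β‑hydroxy‑13‑norgermacra‑1(10)E,4E‑dien‑12,6α‑olide, via diol ester 11 (not isolated)
Conditions: Me4NBH(OAc)3, MeCN/AcOH 1:1, −30 °C; aq. NaHCO3; then DBU (10 mol %), CH2Cl2, 23 °C
Reagents that add atoms: none
Why: In the Evans–Saksena reduction the acetoxyborohydride bound to the axial 8β‑oxygen delivers hydride intramolecularly to the β‑face of C‑6 and gives the 1,3‑anti diol (6α‑OH); only the strain‑free trans‑6α,12‑lactone then closes, which is the lactone preferred in 6α,8β‑dioxygenated germacradienes.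

**Step 8**
Reactants: 12 the hydroxy lactone
Product: 15 eupatolide (8β‑hydroxygermacra‑1(10)E,4E,11(13)‑trien‑12,6α‑olide), via Mannich base 13 (not isolated), via methiodide 14 (not isolated)
Conditions: LiN(iPr)2 (2.2 equiv), THF, −78 °C; CH2=NMe2+ I−; H2O; MeI, MeOH; aq. NaHCO3
Reagents that add atoms: N,N‑dimethylmethyleneiminium iodide, C=[N+](C)C.[I-]
Why: Mannich methylenation of the alkoxide–lactone enolate dianion followed by quaternisation and E1cB loss of trimethylamine introduces C‑13; the enolised lactone is protected from attack by the 8‑alkoxide.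

**Step 9**
Reactants: 15 eupatolide; 16 tigloyl chloride ((E)‑2‑methylbut‑2‑enoyl chloride)
Product: 17 8‑O‑tigloyleupatolide
Conditions: Et3N, DMAP (cat.), CH2Cl2, 0 → 23 °C
Reagents that add atoms: none
Why: DMAP‑catalysed acylation esterifies the only free hydroxyl with retention at C‑8, and the E‑configured tiglate does not isomerise.

**Step 10**
Reactants: 17 8‑O‑tigloyleupatolide
Product: 18 1β,10α:4α,5β‑diepoxy‑8β‑tigloyloxygermacr‑11(13)‑en‑12,6α‑olide (target)
Conditions: mCPBA (2.3 equiv), Na2HPO4, CH2Cl2, 0 °C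
Reagents that add atoms: 3‑chloroperoxybenzoic acid, O=C(OO)c1cccc(Cl)c1
Why: Prilezhaev epoxidation attacks only the two electron‑rich trisubstituted ring alkenes, from the outer face of the crown conformer with both methyls β, which sets C‑1, C‑10, C‑4 and C‑5; the tiglate and α‑methylene lactone alkenes are too electron‑poor to react.

**Compound list**
1 | 2,3‑dimethylcyclopent‑2‑en‑1‑one | CC1=C(C)C(=O)CC1 | starting material
2 | (±)‑2,3‑dimethylcyclopent‑2‑en‑1‑ol (one enantiomer drawn) | O[C@H]1CCC(C)=C1C | intermediate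
3 | (±)‑diethyl 2,3‑dimethylcyclopent‑2‑en‑1‑yl phosphate | CCOP(=O)(OCC)O[C@H]1CCC(C)=C1C | intermediate
4 | cyclopent‑4‑ene‑1,3‑dione | O=C1C=CC(=O)C1 | starting material
5 | (±)‑cis‑anti‑cis tricyclic dione phosphate | CCOP(=O)(OCC)O[C@H]1CC[C@]2(C)[C@H]3C(=O)CC(=O)[C@H]3[C@]12C | intermediate
6 | (±)‑cis‑hydroazulene‑5,7‑dione phosphate | CCOP(=O)(OCC)O[C@H]1CC[C@]2(C)CC(=O)CC(=O)C[C@]12C | intermediate
7 | methyl bromoacetate | COC(=O)CBr | starting material
8 | lithium enolate of (4E,8E)‑5,9‑dimethylcyclodeca‑4,8‑diene‑1,3‑dione | [Li+].[O-]C1=CC(=O)/C=C(C)/CC/C=C(C)/C1 | intermediate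
9 | methyl 2‑[(3E,7E)‑4,8‑dimethyl‑2,10‑dioxocyclodeca‑3,7‑dien‑1‑yl]acetate (C‑7 labile) | O=C1C(CC(=O)OC)C(=O)/C=C(C)/CC/C=C(C)/C1 | intermediate
10 | methyl 8β‑hydroxy‑6‑oxo‑13‑norgermacra‑1(10)E,4E‑dien‑12‑oate | O=C1/C=C(C)/CC/C=C(C)/C[C@@H](O)[C@H]1CC(=O)OC | intermediate
11 | methyl 6α,8β‑dihydroxy‑13‑norgermacra‑1(10)E,4E‑dien‑12‑oate | O[C@@H]1/C=C(C)/CC/C=C(C)/C[C@@H](O)[C@H]1CC(=O)OC | intermediate
12 | 8β‑hydroxy‑13‑norgermacra‑1(10)E,4E‑dien‑12,6α‑olide | O=C1C[C@@H]2[C@H](O)C/C(C)=C/CC/C(C)=C/[C@H]2O1 | intermediate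
13 | 11‑(dimethylaminomethyl) derivative of 12 (C‑11 epimers) | O=C1C(CN(C)C)[C@@H]2[C@H](O)C/C(C)=C/CC/C(C)=C/[C@H]2O1 | intermediate
14 | methiodide of 13 | O=C1C(C[N+](C)(C)C)[C@@H]2[C@H](O)C/C(C)=C/CC/C(C)=C/[C@H]2O1.[I-] | intermediate
15 | eupatolide | O=C1C(=C)[C@@H]2[C@H](O)C/C(C)=C/CC/C(C)=C/[C@H]2O1 | intermediate
16 | tigloyl chloride | C/C=C(\C)C(=O)Cl | starting material
17 | 8‑O‑tigloyleupatolide | O=C1C(=C)[C@@H]2[C@H](OC(=O)/C(C)=C/C)C/C(C)=C/CC/C(C)=C/[C@H]2O1 | intermediate
18 | 1β,10α:4α,5β‑diepoxy‑8β‑tigloyloxygermacr‑11(13)‑en‑12,6α‑olide | C=C1C(=O)O[C@H]2[C@H]1[C@H](OC(=O)/C(C)=C/C)C[C@@]1(C)O[C@@H]1CC[C@@]1(C)O[C@H]21 | target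

**Step count**
Total steps: 10. Longest linear sequence: 10.

**Steps most likely to fail**

**Step 5 (the new step).**
- Failure modes: cyclopropane closure from a C‑9 carbanion onto C‑1, or a 4Z‑enone.
- The fallback sets out from 6 and comes back at 9.
- It masks the near carbonyl so that a single, regiodefined mono‑enolate performs the known enolate‑assisted 1,4‑fragmentation.
- (MeO)3CH with catalytic TsOH in MeOH gives the 8‑methoxy enone F5 and its 6‑methoxy isomer F6, which are separated.
- F5 is deprotonated kinetically at the α′‑carbon C‑5 with LiN(iPr)2 (1.1 equiv, −78 °C). On warming it fragments to the macrocyclic vinylogous ester F7.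
- Aqueous LiOH followed by mild acidification gives the free diketone F8.
- K2CO3 and 7 in acetone give 9.

**Step 3.**
- Failure modes: oxetane or ene products from the enedione triplet and the electron‑rich alkene.
- The fallback sets out from 3 and comes back at 5.
- It uses an ordinary cyclopentenone chromophore, 4‑(tert‑butyldimethylsilyloxy)cyclopent‑2‑en‑1‑one, in the photocycloaddition.
- The two regioisomeric adducts, the 8‑silyl ether F1 and the 6‑silyl ether F2, are carried on together.
- HF·pyridine gives the 8‑ketol F3 and the 6‑ketol F4.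
- Dess–Martin oxidation converges both on the symmetric dione unit of 5.

**Step 6.**
- Failure modes: wrong carbonyl reduced, 1,4‑reduction, or low syn selectivity on the flexible macrocycle.
- The fallback sets out from 9 and comes back at 10.
- It replaces outer‑sphere metal‑hydride transfer by binding‑pocket control: a dynamic reductive kinetic resolution with a screened NADPH‑dependent ketoreductase (glucose and glucose dehydrogenase recycling, pH 7 buffer).
- This method is known for 2‑alkyl‑1,3‑diketones. It makes no new compound (F0).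

**Further compounds**
F1 | step 3 | 8‑(tert‑butyldimethylsilyloxy)‑6‑oxo photoadduct | CCOP(=O)(OCC)O[C@H]1CC[C@]2(C)[C@H]3C(=O)CC(O[Si](C)(C)C(C)(C)C)[C@H]3[C@]12C
F2 | step 3 | 6‑(tert‑butyldimethylsilyloxy)‑8‑oxo photoadduct | CCOP(=O)(OCC)O[C@H]1CC[C@]2(C)[C@H]3C(O[Si](C)(C)C(C)(C)C)CC(=O)[C@H]3[C@]12C
F3 | step 3 | 8‑hydroxy‑6‑oxo tricycle | CCOP(=O)(OCC)O[C@H]1CC[C@]2(C)[C@H]3C(=O)CC(O)[C@H]3[C@]12C
F4 | step 3 | 6‑hydroxy‑8‑oxo tricycle | CCOP(=O)(OCC)O[C@H]1CC[C@]2(C)[C@H]3C(O)CC(=O)[C@H]3[C@]12C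
F5 | step 5 | 8‑methoxy‑7‑en‑6‑one of the hydroazulene phosphate | CCOP(=O)(OCC)O[C@H]1CC[C@]2(C)CC(=O)C=C(OC)C[C@]12C
F6 | step 5 | 6‑methoxy‑6‑en‑8‑one isomer | CCOP(=O)(OCC)O[C@H]1CC[C@]2(C)CC(OC)=CC(=O)C[C@]12C
F7 | step 5 | ten‑membered vinylogous methyl ester | COC1=CC(=O)/C=C(C)/CC/C=C(C)/C1
F8 | step 5 | (4E,8E)‑5,9‑dimethylcyclodeca‑4,8‑diene‑1,3‑dione | O=C1CC(=O)/C=C(C)/CC/C=C(C)/C1
F0 | step 6 | none | none
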